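I had 3 questions about this flask, and the earlier runs were what I had to answer them with.

| flask | left-handed substrate | right-handed substrate | partner | free catalyst | racemization catalyst | remark | time |
|---|---|---|---|---|---|---|---|
| east | 0.050 M | 0.050 M | 0.40 M | 0.14 mM | 2.6 mM | run made earlier |  |
| north | 0.075 M | 0.075 M | 0.40 M | 0.14 mM | 2.6 mM | run made earlier |  |
| flask | 0.10 M | 0.10 M | 0.400 M | 0.14 mM | 2.6 mM |  | 25 min |

| run | time / min | left-handed product / % | right-handed product / % | left-handed substrate / % |
|---|---|---|---|---|
| east | 4.00 | 60.6 | 20.4 | 8.0 |
| east | 10.0 | 62.4 | 21.0 | 8.5 |
| east | 20.0 | 62.1 | 21.4 | 7.8 |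
| east | 30.0 | 62.6 | 22.3 | 7.6 |
| north | 2.50 | 56.3 | 19.6 | 12.3 |
| north | 6.00 | 59.3 | 20.5 | 10.0 |
| north | 12.0 | 60.3 | 21.3 | 10.1 |
| north | 30.0 | 58.9 | 20.2 | 9.8 |

(each reading ± 0.5 percentage points)

* left-handed product and right-handed product together, in percent of the left-handed substrate and right-handed substrate charged together, at 25 min
* excess of left-handed product over right-handed product in the product at 25 min
* whether the exchange between left-handed substrate and right-handed substrate keeps pace with the reaction: how far the product's excess at 25 min gets from its value without exchange to its value with instant exchange (above 80% keeps pace, below 20% hardly takes part, else lags behind)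

- free catalyst is single-handed; left-handed substrate and right-handed substrate are mirror images of each other, charged as a racemate, each of them at the stated concentration
- what was read earlier has a scatter of 0.5 percentage points, one standard deviation
- steps thought possible: partner + free catalyst + left-handed substrate -> free catalyst + left-handed product; partner + free catalyst + right-handed substrate -> free catalyst + right-handed product; left-handed substrate + racemization catalyst <-> right-handed substrate + racemization catalyst; free catalyst -> spent catalyst; partner -> decomposed reagent; 2 racemization catalyst <-> resting dimer
- an excess is below zero if the other one leads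

I followed the rate. I called the drive the rate per substrate left and per partner not drawn by the reaction. Its time sum is the exposure: the natural logarithm of the partner fraction not drawn over the substrate fraction left, divided by partner charge less the charge of both substrates together. The north plateau stood at 80.2% reacted, which gave an exposure of 5.04 L mol⁻¹. I took north because its charge lay nearer this flask than east's.

The north reading at 2.50 min showed 75.9% reacted, an exposure of 4.35 L mol⁻¹. From that one reading, the drive lost a power of ten every 2.89 min.

So I reckoned that this flask's substrate fraction started falling at 1.61 min⁻¹. At this charge, the exposure gave 77.7% reacted. By 25 min, I reckoned, substrate loss slowed the rate by a factor of 4.48, and the reaction's draw on partner by 1.64. At the pace read from north, the drive fell 8.65 powers of ten in this flask, far more than either. At that pace, nearly all of the exposure had accrued by then.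

The forecast gave 77.5%, an excess of 48.7% and the verdict keeps pace, holding that “The catalyst therefore dies early”. My figure and its yield lay 0.20 percentage points apart.

The flask gave 77.1%, an excess of 48.9% and the verdict keeps pace, 92% of the way.

    partner + free catalyst + left-handed substrate → free catalyst + left-handed product (k = 40000 L² mol⁻² min⁻¹)
    partner + free catalyst + right-handed substrate → free catalyst + right-handed product (k = 13000 L² mol⁻² min⁻¹)
    left-handed substrate + racemization catalyst ⇌ right-handed substrate + racemization catalyst, rate k3*[racemization catalyst]*[left-handed substrate] forward; the back reaction follows from the equilibrium constant (k = 2700 L mol⁻¹ min⁻¹)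
    free catalyst → spent catalyst (k = 0.190 min⁻¹)
    partner → decomposed reagent (k = 0.470 min⁻¹)
    2 racemization catalyst ⇌ resting dimer (K = 7.80 L mol⁻¹, k = 41.0 L mol⁻¹ min⁻¹)

At 25.0 min this flask held 0% of its partner, the limiting reagent, with 0.246 M of decomposed reagent, beside 99.1% spent catalyst. Its own yield gave an exposure of 4.93 L mol⁻¹, against my 5.04 L mol⁻¹. For the neighbour charged with 5.6 × 10⁻⁴ M of free catalyst, I multiplied the exposure by 4.00. That gave 99.1%, and that neighbour flask gave 99.0%.

The numbers in the tables are calculated from invented constants; noise was put on by code.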